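(The runs were computed on assumed constants; scatter was added.)

4 questions stand on 3 flasks, and the earlier runs hold one number that answers most of them.

| flask | substrate | partner | remark | time |
|---|---|---|---|---|
| theta | 0.10 M | 1.05 equiv | run made earlier |  |
| alpha | 0.067 M | 1.05 equiv | run made earlier |  |
| epsilon | 0.15 M | 1.05 equiv | run made earlier |  |
| north-east | 0.10 M | 1.05 equiv | everything together at the start | 4.0 min |
| south-east | 0.10 M (fed, over 3.0 min) | 1.05 equiv | all else is in the flask from the start; the feed brings no volume worth counting | 4.0 min |
| west | 0.10 M | 1.05 equiv (fed, over 3.0 min) | all else is in the flask from the start; the feed brings no volume worth counting | 4.0 min |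

| run | time / min | target / % | homo dimer / % |
|---|---|---|---|
| theta | 0.333 | 16.9 | 0.9 |
| theta | 0.667 | 25.2 | 0.1 |
| theta | 1.00 | 27.0 | 0.6 |
| theta | 2.00 | 27.1 | 1.8 |
| theta | 4.00 | 27.4 | 3.8 |
| alpha | 0.333 | 11.1 | 0.7 |
| alpha | 0.667 | 18.9 | 1.4 |
| alpha | 1.00 | 20.8 | 0.2 |
| alpha | 2.00 | 20.9 | 1.7 |
| alpha | 4.00 | 20.2 | 3.1 |
| epsilon | 0.333 | 23.8 | 1.1 |
| epsilon | 1.00 | 35.1 | 0.8 |
| epsilon | 2.00 | 34.3 | 1.9 |
| epsilon | 3.00 | 35.0 | 3.4 |
| epsilon | 4.00 | 35.2 | 4.5 |

(standard deviation of a reading: 0.5 percentage points)

- percentages count the substrate that a species holds: one homo dimer counts as two
- what was read earlier has a scatter of 0.5 percentage points, one standard deviation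
- on the list of suspects stand: substrate + partner -> intermediate + released group; intermediate -> target; partner -> decomposed reagent; 2 substrate -> homo dimer

* the flask with the highest share of target in target plus homo dimer ("all alike" if they lie within 1.5 percentage points) (north-east / south-east / west / all alike)
* share of target in target plus homo dimer at the end, north-east
* share of target in target plus homo dimer at the end, south-east
* share of target in target plus homo dimer at the end, west

Theta and epsilon hold equal equivalents of partner but differ in substrate, 0.10 M against 0.15 M, and target reads 27.4% in theta and 35.2% in epsilon at the last reading. A suspect explains this: partner decays by itself while it also couples with substrate. Let s be substrate as a fraction of its charge and L a constant of the flask. Of the partner lost at any moment, a share s/(s+L) couples, a selectivity factor of sorts. Dividing the two rates removes the clock, and integrating gives, for y, the fraction of the charge coupled: equivalents = y + L·ln[1/(1−y)].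

Theta's plateau gives L = 2.42. This is the loss number, the fraction of the charge at which decay and coupling take partner equally. Epsilon reads 1.61, and it ends higher because this is smaller; scaled to theta's charge it gives 2.41.

North-east repeats theta, so its share is 87.8%. West's slow partner changes no term of the rule, so its target should match theta's, but its substrate stays higher for longer, so its share should sit a little lower.

South-east differs from theta in one thing: s climbs from zero as time over 3.0 min, and even at full charge it stays below L. Theta's reading at 0.333 min stands at 61.7% of its plateau, so partner's lifetime reads about 0.347 min if that rise is taken as a single decay, and the delay of the intermediate is counted in that figure. Integrating then gives my estimate of south-east's target, with s taken as small against L: y ≈ (equivalents/L)·(lifetime/feed time) = 5.01%. Scaling theta's dimer by the integral of s² gives about 3.60%, so my estimate of the share for south-east is 58.2%, below north-east.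

The forecast names north-east, with 87.8%, 54% and 84.8% for north-east, south-east and west, since “partner dies before substrate arrives”.

The flasks give north-east first at 87.8%, then west at 84.5% and south-east at 31.8%.

    substrate + partner → intermediate + released group (k = 0.531 L mol⁻¹ s⁻¹)
    intermediate → target (k = 0.0729 s⁻¹)
    partner → decomposed reagent (k = 0.129 s⁻¹)
    2 substrate → homo dimer (k = 0.00155 L mol⁻¹ s⁻¹)

South-east holds 1.60% target at 4.00 min, beside 0.103 M decomposed reagent. Read backwards with L, that target gives a partner lifetime of 0.111 min, a third of the figure read from theta. North-east's neighbour at 0.40 M substrate has L = 0.606, and its simulated target of 55.5% returns 1.05 equivalents of partner against 1.05 equiv charged.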